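(All runs stem from a simulated flask with made-up constants; scatter was added.)

A small charge, the 0.110 M of starting material in the epsilon run, is where this dispute ends, and I reach it from how the half-time moves with the charge.

| flask | starting material | time |
|---|---|---|
| alpha | 0.500 M |  |
| gamma | 0.300 M |  |
| delta | 0.250 M |  |
| epsilon | 0.110 M | 13 h |

- alpha run (time / h: [product] / M): 2.2: 0.079; 4.3: 0.155; 6.5: 0.223; 8.7: 0.282; 11: 0.333; 13: 0.376
- gamma run (time / h: [product] / M): 2.2: 0.063; 4.3: 0.112; 6.5: 0.156; 8.7: 0.188; 11: 0.216; 13: 0.241
- delta run (time / h: [product] / M): 2.2: 0.060; 4.3: 0.077; 6.5: 0.123; 8.7: 0.163; 11: 0.194; 13: 0.201

(readings scatter by 0.007 M)

1. reaction order in [starting material] at the outset, round the charge of the alpha run, defined at two percent of the starting material turned into product (one fixed amount of product, the same in the runs compared)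
2. the gamma run starts with 0.200 M less of starting material than the alpha run, and with no product. Compared where both hold the same amount of starting material, once fifteen percent of what the gamma run was charged with has turned into product, is the gamma run faster, slower or alike (within a tenth)?
3. product in the epsilon run at 13 h, as a share of the starting material charged

- Overall: starting material -> product.
- Constant volume, constant temperature.
- Bound and free are read together.
- An order is taken over about fifteen percent of the charge, up and down.

My zero of the scale is a flask of order one, whose half-time, the time until half the charge is product, does not change with the charge. Read between the readings, the alpha run reaches half at 7.51 h and the gamma run at 6.20 h. So the half-time order, one minus the logarithm of the ratio of half-times over the logarithm of the ratio of charges (the fractional-life method), reads 0.626. The delta run, at 6.61 h, gives 0.816 against the alpha run, so this reading has a wide margin. Carried down to the epsilon charge, the alpha half-time becomes 4.26 h. Counting that half-time as holding through 13 h, I expect 87.9% of the epsilon charge as product.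

The forecast holds a different view, that “the rate is saturating” through binding before reaction. It gives an order of 0.5, 85% for the epsilon run, and alike for the gamma comparison, an answer I take over because I have no reckoning of my own for it.

The flask gives an order of 0.63, higher than the forecast's, and alike, with a simulated rate ratio of 1.0. The epsilon run gives 88.1%, and the forecast's 85% stands within the margin there.

    2 starting material ⇌ substrate dimer, settled at all times (4.080 M⁻¹)
    starting material → product (0.2088 h⁻¹)

With 0.626, the simulated alpha half-time of 7.57 h shortens at the epsilon charge to 4.29 h, and the epsilon run's 88.1% amounts to an average half-time of 4.23 h.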